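Numbering (bisabolane): ring C1–C6 with OAng on C1 and C2, CH3 (C15) on C3, oxirane on C3/C4, C5 = CH2, side chain C7(=C14H2)–C8H(OAc)–C9H2–C10H=C11Me2 on C6. β is the ring face of the oxirane oxygen, and O1, O2, the oxirane O and C7 are all β.
Enabling feature: the C3–O and C6–C7 bonds stand 1,4-cis across the cyclohexane and C7 can be a carbonyl carbon. Joining O3 to C7 as a lactone turns the ring into a 2-oxabicyclo[2.2.2]octene, the Diels–Alder adduct of 6-methyl-2-pyrone (atoms O3, C3, C2, C1, C6, C7) with a C4=C5 vinyl unit.
Cuts (retro): acetate; C7–C8; both angelates; C7–C14; oxirane C4–O; lactone C7–O3 re-formed; C4–O back to C4–CHO; C1–O and C2–O; last, C5–C6 and C3–C4 together.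
Forward: step 1 makes the carbocycle and the temporary lactone ring at once. The bicycle is dihydroxylated, its formyl activator is degraded to an oxygen leaving group, the lactone is opened and O3 closes the oxirane. The chain then grows at C7 (methyl ketone, enol triflate, coupling with the C8–C13 aldehyde).
Stereochemistry: absolute sense and C4 come from the amine-catalysed endo cycloaddition, C3/C6 from the lactone tether, C1/C2 from osmylation on the lactone side of the bicycle. C4 is inverted in the oxirane closure and C8 is set by a chiral chromium ligand.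

Key step: step 1

Assumption: 6-methyl-2H-pyran-2-one is taken as a catalogue compound.
Assumption: the (4R) ligand of step 12 is taken to direct the alkenylchromium reagent to the aldehyde face that gives 8S; should the hindered partner respond in the opposite sense, the (4S) ligand is used in the same way.

Step 1
Reactants: 1 6-methyl-2H-pyran-2-one; 2 acrolein
Product: 3 (1R,4R,7R)-1-methyl-3-oxo-2-oxabicyclo[2.2.2]oct-5-ene-7-carbaldehyde (endo adduct; lactone bridge O3–C7 β; 4α-CHO syn to C1=C2)
Conditions: (5S)-5-benzyl-2,2,3-trimethylimidazolidin-4-one·HCl (20 mol %), 2 (5 equiv), MeCN–H2O 95:5, 8 kbar, 25 °C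
Reagents that add atoms: none
Why: Proposed new method: acrolein condenses with the amine salt to an (E)-iminium ion whose low LUMO meets the pyrone HOMO in an asynchronous, concerted [4πs+2πs] cycloaddition, in which the enol-ester terminus (pyrone C3 = target C6) bonds first to the iminium CH2 (C5), the charge building at pyrone C6 (= target C3) is carried by the ring oxygen and the methyl group and is quenched by the enamine carbon (C4), and hydrolysis frees 3 and the catalyst. The closest known reaction types are the imidazolidinone-catalysed Diels–Alder reactions of acrolein with 1,3-cyclohexadiene and 1-acetoxybutadiene and the uncatalysed hyperbaric cycloadditions of 2-pyrones with acrylic dienophiles; new is their union, with pressure (strongly negative activation volume) making up for the partial aromaticity of the pyrone at a temperature at which the adduct keeps its CO2, and covalent activation chosen because it cannot be poisoned by the Lewis-basic pyrone carbonyl. One ring is closed, the C1–C6 carbocycle, by intermolecular suprafacial addition across the two pyrone termini, which turns the flat lactone into the O3–C7 bridge of a 2-oxabicyclo[2.2.2]octene. C3 and C6 are fixed relative to each other by that bridge (O on C3 and C7 on C6 must be cis), C4 by the endo rule (iminium under the diene, hence formyl syn to C1=C2 and anti-periplanar to the bridge oxygen), and the absolute sense by the benzyl group of the catalyst, which covers one face of the iminium ion and is assigned by analogy with the cyclohexadiene case. The step needs regioselectivity (formyl-bearing carbon next to the methyl-bearing carbon), secured by the push–pull polarisation of the pyrone and sharpened by the cationic dienophile, endo selectivity, and ring closure in preference to simple conjugate alkylation at pyrone C3, favoured because the enamine and oxocarbenium ends are held within bonding distance.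

Step 2
Reactants: 3 endo adduct
Product: 4 1β,2β-diol of 3 (both OH syn to the lactone bridge)
Conditions: OsO4 (2 mol %), NMO (1.3 equiv), acetone–H2O 9:1, 0 °C to rt
Reagents that add atoms: N-methylmorpholine N-oxide C[N+]1([O-])CCOCC1; water O
Why: Upjohn dihydroxylation, in which OsO4 adds suprafacially to the C1=C2 bridge from the sector next to the flat, substituent-free lactone bridge because the other sector is filled by the endo formyl group on C4 and the endo hydrogen on C5, which sets O1 and O2 β, cis to O3 and C7.

Step 3
Reactants: 4 diol
Product: 5 1β,2β-bis(triethylsilyl) ether of 4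
Conditions: TESOTf (2.4 equiv), 2,6-lutidine, CH2Cl2, −78 to 0 °C
Reagents that add atoms: triethylsilyl triflate CC[Si](CC)(CC)OS(=O)(=O)C(F)(F)F
Why: Silyl ether formation with a silyl triflate and a hindered pyridine base is fast at low temperature, so both β-hydroxyls are capped before O2 can translactonise onto C7, and the non-nucleophilic base leaves the strained lactone and the epimerisable aldehyde alone, no stereocenter being changed.

Step 4
Reactants: 5 bis-silyl ether aldehyde
Product: 6 4α-formate (formyloxy in place of formyl)
Conditions: mCPBA (1.5 equiv), CH2Cl2–aq. pH 7 phosphate buffer, 0 °C to rt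
Reagents that add atoms: mCPBA O=C(OO)c1cccc(Cl)c1
Why: Baeyer–Villiger oxidation of an α-branched aldehyde, in whose Criegee adduct the secondary carbon C4 migrates in preference to hydrogen and with retention, so the formyl activator becomes an oxygen substituent that stays α, anti to O3.

Step 5
Reactants: 6 formate lactone
Product: 7 Weinreb amide diol (6β-C(O)N(OMe)Me; 1β,2β-bis-OTES; 3β-OH/3α-CH3; 4α-OH)
Conditions: MeNH(OMe)·HCl (6 equiv), iPrMgCl (12 equiv), THF, −20 to 0 °C
Reagents that add atoms: N,O-dimethylhydroxylamine hydrochloride CNOC.Cl
Why: Weinreb aminolysis with the chloromagnesium amide, in which relief of the boat strain of the bicyclic δ-lactone drives acyl–oxygen cleavage at C7, the same reagent cleaves the formate, the silyl ethers are inert and no stereocenter is touched, so the temporary ring is removed and the trans 3β,4α-diol is laid bare.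

Step 6
Reactants: 7 Weinreb amide diol
Product: 9 3β,4β-epoxy Weinreb amide, via C4 mesylate 8 (not isolated)
Conditions: MsCl (1.2 equiv), Et3N, CH2Cl2, −20 °C; then K2CO3, MeOH, 0 °C to rt
Reagents that add atoms: methanesulfonyl chloride CS(=O)(=O)Cl (its atoms stay only in 8)
Why: Sulfene mesylation picks the secondary 4α-hydroxyl over the tertiary 3β-hydroxyl, and mild base then triggers the 3-exo-tet closure known from trans-halohydrins through the trans-diaxial conformer, O3 displacing the mesylate with inversion at C4 so that the oxirane lies on the β face.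

Step 7
Reactants: 9 epoxy Weinreb amide
Product: 10 methyl ketone (6β-acetyl)
Conditions: MeMgBr (3 equiv), THF, −20 to 0 °C
Reagents that add atoms: methylmagnesium bromide C[Mg]Br
Why: Weinreb ketone synthesis, in which the chelated tetrahedral adduct stops at single addition and the low temperature spares the oxirane, the silyl ethers and the C6 stereocenter.

Step 8
Reactants: 10 methyl ketone
Product: 12 enol triflate C7(OTf)=C14H2, via potassium enolate 11 (not isolated)
Conditions: KN(SiMe3)2 (1.1 equiv), THF, −78 °C; then N-(5-chloropyridin-2-yl)bis(trifluoromethanesulfonimide), −78 °C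
Reagents that add atoms: N-(5-chloropyridin-2-yl)bis(trifluoromethanesulfonimide) O=S(=O)(N(c1ccc(Cl)cn1)S(=O)(=O)C(F)(F)F)C(F)(F)F
Why: Kinetic enolate formation and O-triflation, in which the bulky amide takes the open methyl protons (C14) rather than the tertiary H6, the pyridyl triflimide traps the enolate at −78 °C before it can equilibrate towards β-elimination of O1, and attack on the oxirane is geometrically barred because side chain and oxirane oxygen share the β face.

Step 9
Reactants: 12 enol triflate
Product: 13 1β,2β-diol enol triflate
Conditions: Et3N·3HF, MeCN, rt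
Reagents that add atoms: none
Why: Fluoride desilylation under almost neutral conditions removes both triethylsilyl groups without base-induced elimination of the enol triflate to an alkyne and without acid opening of the oxirane, and Payne rearrangement is impossible because O2 and the oxirane oxygen are cis.

Step 10
Reactants: 13 diol enol triflate; 14 angelic acid
Product: 16 1β,2β-bis(angelate) enol triflate, via mixed anhydride 15 (not isolated)
Conditions: 14 (6 equiv), 2,4,6-trichlorobenzoyl chloride (6 equiv), Et3N (14 equiv), toluene, rt; then 13, 80 °C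
Reagents that add atoms: 2,4,6-trichlorobenzoyl chloride O=C(Cl)c1c(Cl)cc(Cl)cc1Cl (its atoms stay only in 15)
Why: Yamaguchi-type mixed-anhydride acylation run thermally and without a nucleophilic catalyst, the conditions known to transfer the (Z)-2-methylbut-2-enoyl group to hindered secondary alcohols without Z-to-E isomerisation, the excess amine holding the liberated acid as its salt so that the oxirane survives.

Step 11
Reactants: 17 4-methylpent-3-en-1-ol
Product: 18 4-methylpent-3-enal
Conditions: Dess–Martin periodinane, pyridine, CH2Cl2, 0 °C; used at once as a solution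
Reagents that add atoms: none
Why: Dess–Martin oxidation is neutral when buffered with pyridine and stops at the aldehyde, so the β,γ-double bond should not move into conjugation.

Step 12
Reactants: 16 bis(angelate) enol triflate; 18 4-methylpent-3-enal
Product: 19 (8S)-allylic alcohol
Conditions: CrCl2 (4 equiv), N-{2-[(4R)-4-isopropyl-4,5-dihydrooxazol-2-yl]-6-methylphenyl}methanesulfonamide (4.4 equiv), Et3N (4.4 equiv), NiCl2 (5 mol %), 18 (3 equiv), THF, rt
Reagents that add atoms: none
Why: Asymmetric Nozaki–Hiyama–Kishi coupling, in which zerovalent nickel inserts into the C7–OTf bond, transmetallation gives an alkenyl species of trivalent chromium that adds only to the aldehyde in the presence of esters and oxirane, and the chiral sulfonamide ligand on chromium selects the aldehyde face to set 8S.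

Step 13
Reactants: 19 allylic alcohol
Product: 20 target CNP0188566.2
Conditions: Ac2O, pyridine, DMAP (cat.), CH2Cl2, 0 °C
Reagents that add atoms: acetic anhydride CC(=O)OC(C)=O
Why: Standard DMAP-catalysed acetylation of the only free hydroxyl proceeds with retention at C8 and is too mild to isomerise the angelates or open the oxirane.

Compound list
1 | 6-methyl-2H-pyran-2-one | CC1=CC=CC(=O)O1 | starting material
2 | acrolein | C=CC=O | starting material
3 | (1R,4R,7R)-1-methyl-3-oxo-2-oxabicyclo[2.2.2]oct-5-ene-7-carbaldehyde (endo; O3–C7 bridge β, 4α-CHO) | [C@H]12C[C@@H](C=O)[C@](C)(OC1=O)C=C2 | intermediate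
4 | 1β,2β-diol of 3 | [C@H]12C[C@@H](C=O)[C@](C)(OC1=O)[C@H](O)[C@@H]2O | intermediate
5 | 1β,2β-bis(triethylsilyl) ether of 4 | [C@H]12C[C@@H](C=O)[C@](C)(OC1=O)[C@H](O[Si](CC)(CC)CC)[C@@H]2O[Si](CC)(CC)CC | intermediate
6 | 4α-formate lactone | [C@H]12C[C@@H](OC=O)[C@](C)(OC1=O)[C@H](O[Si](CC)(CC)CC)[C@@H]2O[Si](CC)(CC)CC | intermediate
7 | Weinreb amide, 3β-OH, 4α-OH, 1β,2β-bis-OTES | CON(C)C(=O)[C@@H]1C[C@@H](O)[C@](C)(O)[C@H](O[Si](CC)(CC)CC)[C@@H]1O[Si](CC)(CC)CC | intermediate
8 | 4α-mesylate of 7 | CON(C)C(=O)[C@@H]1C[C@@H](OS(C)(=O)=O)[C@](C)(O)[C@H](O[Si](CC)(CC)CC)[C@@H]1O[Si](CC)(CC)CC | intermediate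
9 | 3β,4β-epoxy Weinreb amide | CON(C)C(=O)[C@@H]1C[C@@H]2O[C@]2(C)[C@H](O[Si](CC)(CC)CC)[C@@H]1O[Si](CC)(CC)CC | intermediate
10 | 6β-acetyl epoxide (methyl ketone) | CC(=O)[C@@H]1C[C@@H]2O[C@]2(C)[C@H](O[Si](CC)(CC)CC)[C@@H]1O[Si](CC)(CC)CC | intermediate
11 | potassium enolate (C7=C14) of 10 | C=C([O-])[C@@H]1C[C@@H]2O[C@]2(C)[C@H](O[Si](CC)(CC)CC)[C@@H]1O[Si](CC)(CC)CC.[K+] | intermediate
12 | enol triflate, bis-OTES | C=C(OS(=O)(=O)C(F)(F)F)[C@@H]1C[C@@H]2O[C@]2(C)[C@H](O[Si](CC)(CC)CC)[C@@H]1O[Si](CC)(CC)CC | intermediate
13 | enol triflate, 1β,2β-diol | C=C(OS(=O)(=O)C(F)(F)F)[C@@H]1C[C@@H]2O[C@]2(C)[C@H](O)[C@@H]1O | intermediate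
14 | angelic acid, (Z)-2-methylbut-2-enoic acid | C/C=C(/C)C(=O)O | starting material
15 | angelic 2,4,6-trichlorobenzoic anhydride | C/C=C(/C)C(=O)OC(=O)c1c(Cl)cc(Cl)cc1Cl | intermediate
16 | enol triflate, 1β,2β-bis(angelate) | C=C(OS(=O)(=O)C(F)(F)F)[C@@H]1C[C@@H]2O[C@]2(C)[C@H](OC(=O)/C(C)=C\C)[C@@H]1OC(=O)/C(C)=C\C | intermediate
17 | 4-methylpent-3-en-1-ol | CC(C)=CCCO | starting material
18 | 4-methylpent-3-enal | CC(C)=CCC=O | intermediate
19 | (8S)-8-hydroxy-1β,2β-bis(angeloyloxy)-3β,4β-epoxybisabola-7(14),10-diene | C=C([C@H](CC=C(C)C)O)[C@@H]1C[C@@H]2O[C@]2(C)[C@H](OC(=O)/C(C)=C\C)[C@@H]1OC(=O)/C(C)=C\C | intermediate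
20 | (1R,2R,3S,4S,6S,8S)-8-acetoxy-1,2-bis(angeloyloxy)-3,4-epoxybisabola-7(14),10-diene | C=C([C@H](CC=C(C)C)OC(C)=O)[C@@H]1C[C@@H]2O[C@]2(C)[C@H](OC(=O)/C(C)=C\C)[C@@H]1OC(=O)/C(C)=C\C | target

Total steps: 13. Longest linear sequence: 12 (steps 1–10, 12, 13).

Steps most likely to fail

Step 1. The cycloaddition may be too slow to outrun oligomerisation of acrolein. The polar intermediate may lose a proton and end as simple C-alkylation of the pyrone. An uncatalysed background reaction under pressure may also erode the enantiomeric purity. The fallback uses known chemistry and takes the absolute configuration from a resolution instead of from catalysis. Setting out from 1 and 2, the uncatalysed hyperbaric cycloaddition (CH2Cl2, 12–14 kbar, 25–40 °C, trace of hydroquinone) should give 3 together with its mirror image ent-3 F1. Condensation of this racemate with (1R,2R)-N,N'-dimethyl-1,2-diphenylethane-1,2-diamine (Et2O, molecular sieves, rt) gives two diastereomeric imidazolidines, the aminal of 3 F2 and the aminal of ent-3 F3. These are separated by chromatography or crystallisation. Brief hydrolysis of F2 (dilute aq. HCl–Et2O, 0 °C) comes back to the route at 3.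

Step 12. The facial selectivity at the aldehyde may be poor if the ligand and the hindered alkenylchromium reagent are mismatched, and the aldehyde may drift into conjugation during a slow coupling. The fallback sets C8 by reduction instead of by addition. Setting out from 16 and 18, the ligand-free coupling (CrCl2, NiCl2 cat., DMF, rt) gives 19 mixed with its 8R epimer F4. Dess–Martin oxidation of the mixture (pyridine, CH2Cl2, 0 °C) converges on the α-methylene ketone F5. Corey–Bakshi–Shibata reduction with (R)-2-methyl-oxazaborolidine and catecholborane (toluene, −78 °C), the branched alkenyl group acting as the large substituent, comes back to the route at 19.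

Step 10. The second acylation of the crowded cis-diol may stall, and prolonged heating may bring Z-to-E isomerisation of the acyl group or opening of the oxirane. The fallback builds the Z-alkene on the ester instead of transferring it. Setting out from 13, esterification with 2-[bis(2,2,2-trifluoroethoxy)phosphoryl]propanoic acid (EDC·HCl, DMAP, CH2Cl2, rt), which has no double bond to isomerise, gives the bis(phosphonopropionate) F6. A twofold Still–Gennari olefination (KN(SiMe3)2, 18-crown-6, THF, −78 °C; acetaldehyde) comes back to the route at 16.

Further compounds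
F1 | step 1 | ent-3, mirror image of the endo adduct | [C@@H]12C[C@H](C=O)[C@@](C)(OC1=O)C=C2
F2 | step 1 | imidazolidine (aminal) of 3 with the (1R,2R)-diamine | [C@H]12C[C@@H](C3N(C)[C@H](c4ccccc4)[C@@H](c4ccccc4)N3C)[C@](C)(OC1=O)C=C2
F3 | step 1 | imidazolidine (aminal) of ent-3 with the (1R,2R)-diamine | [C@@H]12C[C@H](C3N(C)[C@H](c4ccccc4)[C@@H](c4ccccc4)N3C)[C@@](C)(OC1=O)C=C2
F4 | step 12 | 8R epimer of 19 | C=C([C@@H](CC=C(C)C)O)[C@@H]1C[C@@H]2O[C@]2(C)[C@H](OC(=O)/C(C)=C\C)[C@@H]1OC(=O)/C(C)=C\C
F5 | step 12 | C8 ketone (α-methylene ketone) | C=C(C(=O)CC=C(C)C)[C@@H]1C[C@@H]2O[C@]2(C)[C@H](OC(=O)/C(C)=C\C)[C@@H]1OC(=O)/C(C)=C\C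
F6 | step 10 | 1β,2β-bis[2-(bis(2,2,2-trifluoroethoxy)phosphoryl)propanoate] of 13 | C=C(OS(=O)(=O)C(F)(F)F)[C@@H]1C[C@@H]2O[C@]2(C)[C@H](OC(=O)C(C)P(=O)(OCC(F)(F)F)OCC(F)(F)F)[C@@H]1OC(=O)C(C)P(=O)(OCC(F)(F)F)OCC(F)(F)F
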